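**Retrosynthetic overview**
- Target ⇐ its nona-O-benzyl ether (global hydrogenolysis last).
- Benzyl ether ⇐ (2S)-2,4-diaryl-2H-chromene by hydroboration–oxidation; the single C2 stereocentre relays C3 and C4 (2,3-trans-3,4-trans).
- Chromene ⇐ C4–C5′ bond by a polarity-reversed coupling: the flavanone carbonyl carbon (normally an electrophile) reacts as a nucleophilic diazo carbon from its N-tosylhydrazone with a 5-iodoflavonol.
- Flavanone ⇐ chromone + arylboronic acid (asymmetric 1,4-addition sets C2). Iodoflavonol ⇐ flavonol (Algar–Flynn–Oyamada), O-benzylation, carbonyl-directed C5–H iodination.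
- Ring order: both pyranone rings are built first from one common acetophenone; the two bicyclic halves are then joined and no ring is closed after the union.

Assumption: the SMILES is read as a (2R,3S,4R) upper unit (2-aryl and 4-aryl on one face, 3-OH on the other); in step 3 the (S)-diphosphine is taken to give the (2S)-flavanone by analogy with (S)-biaryl-diphosphine rhodium additions to cyclic enones, and the mirror-image ligand is used if a trial run shows the opposite sense.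

**Step 1**
Reactants: 1 1-(2,3,4-trihydroxyphenyl)ethanone
Product: 2 1-[3,4-bis(benzyloxy)-2-hydroxyphenyl]ethanone
Conditions: BnBr (2.1 equiv), K2CO3 (2.2 equiv), DMF, rt
Reagents that add atoms: benzyl bromide, BrCc1ccccc1
Why: Williamson etherification; the 2-OH is hydrogen-bonded to the acetyl group and its phenoxide is the least nucleophilic, so two equivalents of bromide benzylate only the 3- and 4-OH.

**Step 2**
Reactants: 2 1-[3,4-bis(benzyloxy)-2-hydroxyphenyl]ethanone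
Product: 4 7,8-bis(benzyloxy)-4H-chromen-4-one, via enaminone 3 (not isolated)
Conditions: Me2NCH(OMe)2, toluene, 100 °C; then 2 M HCl, CH2Cl2, 40 °C
Reagents that add atoms: N,N-dimethylformamide dimethyl acetal, COC(OC)N(C)C
Why: Enaminone route to chromones: condensation at the acetyl methyl group, then acid-mediated conjugate addition of the phenol and loss of dimethylamine.

**Step 3**
Reactants: 4 7,8-bis(benzyloxy)-4H-chromen-4-one; 5 [3,4-bis(benzyloxy)phenyl]boronic acid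
Product: 6 (2S)-7,8-bis(benzyloxy)-2-[3,4-bis(benzyloxy)phenyl]chroman-4-one
Conditions: [RhCl(C2H4)2]2 (2.5 mol %), (S)-MeO-F12-BIPHEP (5.5 mol %), K3PO4 (0.5 equiv), 5 (2.5 equiv), toluene/H2O (10:1), 50 °C
Reagents that add atoms: none
Why: Rhodium-catalysed asymmetric 1,4-addition of an arylboronic acid to a chromone (Hayashi–Miyaura type); the chiral diphosphine controls the face of C2 to which the aryl group is delivered, giving the (2S)-flavanone, and the nearly neutral medium avoids ring-opening to the chalcone.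

**Step 4**
Reactants: 2 1-[3,4-bis(benzyloxy)-2-hydroxyphenyl]ethanone; 7 3,4-bis(benzyloxy)benzaldehyde
Product: 10 7,8-bis(benzyloxy)-2-[3,4-bis(benzyloxy)phenyl]-3-hydroxy-4H-chromen-4-one, via chalcone 8 (not isolated), via dihydroflavonol 9 (not isolated)
Conditions: KOH (aq), EtOH/THF, rt; then 30% H2O2, 0 °C to rt
Reagents that add atoms: hydrogen peroxide, OO
Why: Claisen–Schmidt condensation followed by Algar–Flynn–Oyamada oxidative cyclisation; a 2′-hydroxychalcone without a 6′-substituent gives the flavonol and not the aurone.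

**Step 5**
Reactants: 10 7,8-bis(benzyloxy)-2-[3,4-bis(benzyloxy)phenyl]-3-hydroxy-4H-chromen-4-one
Product: 11 3,7,8-tris(benzyloxy)-2-[3,4-bis(benzyloxy)phenyl]-4H-chromen-4-one
Conditions: BnBr (1.5 equiv), K2CO3, DMF, 60 °C
Reagents that add atoms: benzyl bromide, BrCc1ccccc1
Why: Williamson etherification of the acidic 3-OH, which must be masked so that only the C4 carbonyl binds the metal in step 6.

**Step 6**
Reactants: 11 3,7,8-tris(benzyloxy)-2-[3,4-bis(benzyloxy)phenyl]-4H-chromen-4-one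
Product: 12 3,7,8-tris(benzyloxy)-2-[3,4-bis(benzyloxy)phenyl]-5-iodo-4H-chromen-4-one
Conditions: [Cp*RhCl2]2 (2.5 mol %), AgSbF6 (10 mol %), N-iodosuccinimide (1.2 equiv), PivOH (1.1 equiv), 1,2-dichloroethane, 60 °C, dark
Reagents that add atoms: N-iodosuccinimide, O=C1CCC(=O)N1I
Why: Proposed new method: the C4 carbonyl oxygen binds cationic Cp*Rh (trivalent rhodium) and directs carboxylate-assisted metalation of the peri C5–H through a five-membered rhodacycle, which N-iodosuccinimide iodinates; the closest known reaction types are ketone-directed Cp*Rh-catalysed ortho-halogenation of aryl ketones with N-halosuccinimides and carbonyl-directed C5–H functionalisation of chromones and flavones.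

**Step 7**
Reactants: 6 (2S)-7,8-bis(benzyloxy)-2-[3,4-bis(benzyloxy)phenyl]chroman-4-one; 12 3,7,8-tris(benzyloxy)-2-[3,4-bis(benzyloxy)phenyl]-5-iodo-4H-chromen-4-one
Product: 15 3,7,8-tris(benzyloxy)-2-[3,4-bis(benzyloxy)phenyl]-5-{(2S)-7,8-bis(benzyloxy)-2-[3,4-bis(benzyloxy)phenyl]-2H-chromen-4-yl}-4H-chromen-4-one, via tosylhydrazone 13 (not isolated), via diazo compound 14 (not isolated)
Conditions: 6 (1.2 equiv), TsNHNH2 (1.3 equiv), 1,4-dioxane, 70 °C; then 12 (1.0 equiv), Pd2(dba)3 (2.5 mol %), XPhos (10 mol %), Cs2CO3 (2.5 equiv), 90 °C, Ar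
Reagents that add atoms: none
Why: Barluenga–Valdés coupling: the sulfonylhydrazone turns the normally electrophilic C4 carbonyl carbon of 6 into a nucleophilic diazo carbon (a vinyl-anion equivalent of the ketone) that attacks the electrophilic arylpalladium from 12, and carbene migratory insertion with β-hydride elimination toward C3 gives the C3=C4 alkene; C2 keeps its configuration because no enolate of 6 is formed and carbonate is too weak to deprotonate the product.

**Step 8**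
Reactants: 15 the (2S)-2,4-diaryl-2H-chromene from step 7
Product: 17 3,7,8-tris(benzyloxy)-2-[3,4-bis(benzyloxy)phenyl]-5-{(2R,3S,4R)-7,8-bis(benzyloxy)-2-[3,4-bis(benzyloxy)phenyl]-3-hydroxychroman-4-yl}-4H-chromen-4-one, via alkylborane 16 (not isolated)
Conditions: BH3·THF (1.5 equiv), THF, 0 °C to rt; then aq. NaOH, 30% H2O2, 0 °C
Reagents that add atoms: hydrogen peroxide, OO
Why: Hydroboration–oxidation: boron adds to the less substituted C3 and hydrogen to the doubly benzylic C4, syn and from the face opposite the C2 aryl group, and oxidation proceeds with retention, so the 3-OH is trans to both aryl groups (2R,3S,4R) as in the known conversion of flav-3-enes into 2,3-trans-flavan-3-ols; the cross-conjugated pyranone carbonyl is expected to react with borane much more slowly than the electron-rich styrene-type alkene.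

**Step 9**
Reactants: 17 the nona-O-benzyl ether from step 8
Product: 18 2-(3,4-dihydroxyphenyl)-5-[(2R,3S,4R)-2-(3,4-dihydroxyphenyl)-3,7,8-trihydroxychroman-4-yl]-3,7,8-trihydroxy-4H-chromen-4-one
Conditions: H2 (1 atm), Pd(OH)2/C, THF/MeOH (1:1), rt; filtration under Ar
Reagents that add atoms: none
Why: Hydrogenolysis of the nine benzyl ethers; at 1 atm and room temperature the tetrasubstituted C2=C3 bond of the flavonol and the benzylic C2–O1 and C4–aryl bonds of the flavan unit are retained, as in the usual deprotection of benzylated flavonols and proanthocyanidins, and no stereocentre is touched.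

**Compound list**
1 | 1-(2,3,4-trihydroxyphenyl)ethanone | CC(=O)c1ccc(O)c(O)c1O | starting material
2 | 1-[3,4-bis(benzyloxy)-2-hydroxyphenyl]ethanone | CC(=O)c1ccc(OCc2ccccc2)c(OCc2ccccc2)c1O | intermediate
3 | (E)-1-[3,4-bis(benzyloxy)-2-hydroxyphenyl]-3-(dimethylamino)prop-2-en-1-one | CN(C)/C=C/C(=O)c1ccc(OCc2ccccc2)c(OCc2ccccc2)c1O | intermediate
4 | 7,8-bis(benzyloxy)-4H-chromen-4-one | O=c1ccoc2c(OCc3ccccc3)c(OCc3ccccc3)ccc12 | intermediate
5 | [3,4-bis(benzyloxy)phenyl]boronic acid | OB(O)c1ccc(OCc2ccccc2)c(OCc2ccccc2)c1 | starting material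
6 | (2S)-7,8-bis(benzyloxy)-2-[3,4-bis(benzyloxy)phenyl]chroman-4-one | O=C1C[C@@H](c2ccc(OCc3ccccc3)c(OCc3ccccc3)c2)Oc2c(OCc3ccccc3)c(OCc3ccccc3)ccc12 | intermediate
7 | 3,4-bis(benzyloxy)benzaldehyde | O=Cc1ccc(OCc2ccccc2)c(OCc2ccccc2)c1 | starting material
8 | (E)-1-[3,4-bis(benzyloxy)-2-hydroxyphenyl]-3-[3,4-bis(benzyloxy)phenyl]prop-2-en-1-one | O=C(/C=C/c1ccc(OCc2ccccc2)c(OCc2ccccc2)c1)c1ccc(OCc2ccccc2)c(OCc2ccccc2)c1O | intermediate
9 | rac-trans-7,8-bis(benzyloxy)-2-[3,4-bis(benzyloxy)phenyl]-3-hydroxychroman-4-one | O=C1c2ccc(OCc3ccccc3)c(OCc3ccccc3)c2OC(c2ccc(OCc3ccccc3)c(OCc3ccccc3)c2)C1O | intermediate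
10 | 7,8-bis(benzyloxy)-2-[3,4-bis(benzyloxy)phenyl]-3-hydroxy-4H-chromen-4-one | O=c1c(O)c(-c2ccc(OCc3ccccc3)c(OCc3ccccc3)c2)oc2c(OCc3ccccc3)c(OCc3ccccc3)ccc12 | intermediate
11 | 3,7,8-tris(benzyloxy)-2-[3,4-bis(benzyloxy)phenyl]-4H-chromen-4-one | O=c1c(OCc2ccccc2)c(-c2ccc(OCc3ccccc3)c(OCc3ccccc3)c2)oc2c(OCc3ccccc3)c(OCc3ccccc3)ccc12 | intermediate
12 | 3,7,8-tris(benzyloxy)-2-[3,4-bis(benzyloxy)phenyl]-5-iodo-4H-chromen-4-one | O=c1c(OCc2ccccc2)c(-c2ccc(OCc3ccccc3)c(OCc3ccccc3)c2)oc2c(OCc3ccccc3)c(OCc3ccccc3)cc(I)c12 | intermediate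
13 | N′-tosylhydrazone of 6 | Cc1ccc(cc1)S(=O)(=O)NN=C1C[C@@H](c2ccc(OCc3ccccc3)c(OCc3ccccc3)c2)Oc2c(OCc3ccccc3)c(OCc3ccccc3)ccc12 | intermediate
14 | (2S)-7,8-bis(benzyloxy)-2-[3,4-bis(benzyloxy)phenyl]-4-diazochroman | [N-]=[N+]=C1C[C@@H](c2ccc(OCc3ccccc3)c(OCc3ccccc3)c2)Oc2c(OCc3ccccc3)c(OCc3ccccc3)ccc12 | intermediate
15 | 3,7,8-tris(benzyloxy)-2-[3,4-bis(benzyloxy)phenyl]-5-{(2S)-7,8-bis(benzyloxy)-2-[3,4-bis(benzyloxy)phenyl]-2H-chromen-4-yl}-4H-chromen-4-one | O=c1c(OCc2ccccc2)c(-c2ccc(OCc3ccccc3)c(OCc3ccccc3)c2)oc2c(OCc3ccccc3)c(OCc3ccccc3)cc(C3=C[C@@H](c4ccc(OCc5ccccc5)c(OCc5ccccc5)c4)Oc4c(OCc5ccccc5)c(OCc5ccccc5)ccc34)c12 | intermediate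
16 | C3-boranyl adduct of 15 (boron trans to both aryl groups) | O=c1c(OCc2ccccc2)c(-c2ccc(OCc3ccccc3)c(OCc3ccccc3)c2)oc2c(OCc3ccccc3)c(OCc3ccccc3)cc([C@@H]3c4ccc(OCc5ccccc5)c(OCc5ccccc5)c4O[C@H](c4ccc(OCc5ccccc5)c(OCc5ccccc5)c4)[C@H]3B)c12 | intermediate
17 | 3,7,8-tris(benzyloxy)-2-[3,4-bis(benzyloxy)phenyl]-5-{(2R,3S,4R)-7,8-bis(benzyloxy)-2-[3,4-bis(benzyloxy)phenyl]-3-hydroxychroman-4-yl}-4H-chromen-4-one | O=c1c(OCc2ccccc2)c(-c2ccc(OCc3ccccc3)c(OCc3ccccc3)c2)oc2c(OCc3ccccc3)c(OCc3ccccc3)cc([C@@H]3c4ccc(OCc5ccccc5)c(OCc5ccccc5)c4O[C@H](c4ccc(OCc5ccccc5)c(OCc5ccccc5)c4)[C@H]3O)c12 | intermediate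
18 | 2-(3,4-dihydroxyphenyl)-5-[(2R,3S,4R)-2-(3,4-dihydroxyphenyl)-3,7,8-trihydroxychroman-4-yl]-3,7,8-trihydroxy-4H-chromen-4-one | O=c1c(O)c(-c2ccc(O)c(O)c2)oc2c(O)c(O)cc([C@@H]3c4ccc(O)c(O)c4O[C@H](c4ccc(O)c(O)c4)[C@H]3O)c12 | target

**Step count and risks**
Total steps: 9. Longest linear sequence: 7 (steps 1, 4, 5, 6, 7, 8, 9).

Most likely to fail, in order: step 7, step 6, step 3.

Step 7 (hindered coupling next to the peri carbonyl; possible loss of C2 integrity at 90 °C). The fallback sets out from 6 and comes back at 15. Tf2O with 2,6-di-tert-butyl-4-methylpyridine in CH2Cl2 converts 6, without a free enolate, into the alkenyl triflate F5. Borylation with B2pin2, Pd(dppf)Cl2 and KOAc gives the alkenyl boronate F6, in which C4 is again the nucleophilic partner. Suzuki–Miyaura coupling of F6 with 12 (Pd(dppf)Cl2, K3PO4, dioxane/H2O, 60 °C) gives 15.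

Step 6 (competing electrophilic iodination of the electron-rich benzyloxy arenes, or sluggish C5–H metalation). The fallback sets out from 11 and comes back at 15. Ketone-directed C5–H hydroxylation with [RuCl2(p-cymene)]2 and PhI(OCOCF3)2 in 1,2-dichloroethane gives the 5-hydroxyflavonol ether F3. Tf2O/pyridine converts it into the aryl triflate F4, which takes the place of 12 as the electrophile in the step 7 coupling.

Step 3 (the electron-rich chromone may react slowly or with low enantioselectivity). The fallback sets out from chalcone 8, isolated by stopping step 4 before the peroxide is added, and comes back at 6. NaOAc in refluxing EtOH cyclises 8 to the racemic flavanone F1. Kinetic resolution by asymmetric transfer hydrogenation (RuCl(p-cymene)(TsDPEN), HCO2H/Et3N, using the ligand antipode that reduces the (2R)-ketone faster) converts the unwanted enantiomer into the cis-flavan-4-ol F2 and leaves 6, separated by chromatography.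

Further compounds
F1 | step 3 | rac-7,8-bis(benzyloxy)-2-[3,4-bis(benzyloxy)phenyl]chroman-4-one | O=C1CC(c2ccc(OCc3ccccc3)c(OCc3ccccc3)c2)Oc2c(OCc3ccccc3)c(OCc3ccccc3)ccc12
F2 | step 3 | (2R,4R)-7,8-bis(benzyloxy)-2-[3,4-bis(benzyloxy)phenyl]chroman-4-ol | O[C@@H]1C[C@H](c2ccc(OCc3ccccc3)c(OCc3ccccc3)c2)Oc2c(OCc3ccccc3)c(OCc3ccccc3)ccc12
F3 | step 6 | 3,7,8-tris(benzyloxy)-2-[3,4-bis(benzyloxy)phenyl]-5-hydroxy-4H-chromen-4-one | O=c1c(OCc2ccccc2)c(-c2ccc(OCc3ccccc3)c(OCc3ccccc3)c2)oc2c(OCc3ccccc3)c(OCc3ccccc3)cc(O)c12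
F4 | step 6 | 3,7,8-tris(benzyloxy)-2-[3,4-bis(benzyloxy)phenyl]-4-oxo-4H-chromen-5-yl trifluoromethanesulfonate | O=c1c(OCc2ccccc2)c(-c2ccc(OCc3ccccc3)c(OCc3ccccc3)c2)oc2c(OCc3ccccc3)c(OCc3ccccc3)cc(OS(=O)(=O)C(F)(F)F)c12
F5 | step 7 | (2S)-7,8-bis(benzyloxy)-2-[3,4-bis(benzyloxy)phenyl]-2H-chromen-4-yl trifluoromethanesulfonate | O=S(=O)(OC1=C[C@@H](c2ccc(OCc3ccccc3)c(OCc3ccccc3)c2)Oc2c(OCc3ccccc3)c(OCc3ccccc3)ccc12)C(F)(F)F
F6 | step 7 | (2S)-7,8-bis(benzyloxy)-2-[3,4-bis(benzyloxy)phenyl]-4-(4,4,5,5-tetramethyl-1,3,2-dioxaborolan-2-yl)-2H-chromene | CC1(C)OB(OC1(C)C)C1=C[C@@H](c2ccc(OCc3ccccc3)c(OCc3ccccc3)c2)Oc2c(OCc3ccccc3)c(OCc3ccccc3)ccc12
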